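Ring A, the cyclohexenedione, is opened between its saturated-ketone carbonyl carbon and the spiro carbon it shares with cyclopentane ring B. That spiro carbon lies next to the isopropyl-bearing carbon of ring B and is the α′ carbon of the β-dicarbonyl unit formed by the enone carbonyl, the methyl-bearing carbon and the methoxy-bearing carbon of ring A. A diketone dianion can therefore be acylated at this carbon by a methyl ester, which closes ring A and creates the spiro quaternary stereocentre in one operation. The precursor 20 is ring B carrying the chain C(=O)–CH(Me)–C(=O)–CMe2–CO2Me; ring B comes from a nopinone-derived enone by conjugate addition and enolate ring closure.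

Key step: step 14

Atom names: pinane carbons are numbered C1–C7 as in bicyclo[3.1.1]heptane (C2 is the carbon shared with ring B, C6 carries the gem-dimethyl group). Ring A consists, going round, of the A/B spiro carbon, the enone carbonyl carbon, the methyl-bearing carbon, the methoxy-bearing carbon, the gem-dimethyl carbon and the saturated-ketone carbon. In the open chain of 19 and 20 the corresponding atoms are the ring B methine, the inner ketone, the methyl-bearing carbon, the outer ketone (a carbinol in 19), the gem-dimethyl carbon and the ester carbon. Ring B consists of the A/B spiro carbon, the isopropyl-bearing carbon, two methylenes and pinane C2. "Ring B unit" in the names below means ring B spiro-fused to the pinane as in the target: the future A/B spiro carbon bonded to pinane C2 on the face syn to the gem-dimethyl bridge, the ring B methylene on the face syn to the methylene bridge, and the isopropyl-bearing carbon of R configuration.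

Assumption: 16, 19 and 20 are drawn with the acyl group on the future A/B spiro carbon trans to isopropyl, the arrangement expected after base equilibration. This centre and the methyl-bearing centres of 19 and 20 are erased in step 14, and the carbinol centre of 19 in step 13. Compounds 4 and 5 are drawn as E isomers; a Z isomer would converge in step 8.

Step 1
Reactants: 1 (+)-β-pinene, (1R,5R)-6,6-dimethyl-2-methylidenebicyclo[3.1.1]heptane
Product: 2 (−)-nopinone, (1S,5R)-6,6-dimethylbicyclo[3.1.1]heptan-2-one
Conditions: O3, CH2Cl2/MeOH, −78 °C; then Me2S, −78 °C to rt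
Reagents that add atoms: ozone, [O-][O+]=O
Why: Ozonolysis with reductive work-up cleaves the exocyclic methylidene to the C2 ketone and leaves both bridgehead stereocentres untouched.

Step 2
Reactants: 2 (−)-nopinone; 3 diethyl {2-[methoxy(methyl)amino]-2-oxoethyl}phosphonate
Product: 4 (2E)-2-[(1S,5R)-6,6-dimethylbicyclo[3.1.1]heptan-2-ylidene]-N-methoxy-N-methylacetamide
Conditions: NaH, THF, 0 °C to reflux
Reagents that add atoms: none
Why: Horner–Wadsworth–Emmons olefination of a cyclic ketone by an amide-stabilised phosphonate anion; the isomer with the amide anti to the bridgehead C1 should dominate, and either isomer serves later.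

Step 3
Reactants: 4 unsaturated N-methoxy-N-methylamide
Product: 5 (1E)-1-[(1S,5R)-6,6-dimethylbicyclo[3.1.1]heptan-2-ylidene]butan-2-one
Conditions: EtMgBr, THF, 0 °C; aq. NH4Cl
Reagents that add atoms: ethylmagnesium bromide, CC[Mg]Br
Why: Weinreb ketone synthesis: the chelated tetrahedral adduct persists until work-up, so a single ethyl group is delivered and the hindered β,β-disubstituted alkene is not attacked.

Step 4
Reactants: 6 methyl 4-methyl-3-oxopentanoate
Product: 7 methyl (3S)-3-hydroxy-4-methylpentanoate
Conditions: H2 (50 atm), RuCl2[(R)-BINAP] (0.2 mol %), MeOH, 50 °C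
Reagents that add atoms: none
Why: Noyori asymmetric hydrogenation of a β-keto ester: the chelated ketone is reduced on the face fixed by the (R)-BINAP ligand, the same spatial sense as for methyl acetoacetate, which here carries the S descriptor because isopropyl outranks the CH2CO2Me arm.

Step 5
Reactants: 7 methyl (3S)-3-hydroxy-4-methylpentanoate
Product: 8 methyl (3S)-3-[(tert-butyldimethylsilyl)oxy]-4-methylpentanoate
Conditions: TBSCl, imidazole, DMF, rt
Reagents that add atoms: tert-butyldimethylsilyl chloride, CC(C)(C)[Si](C)(C)Cl
Why: Imidazole-promoted silylation of a secondary alcohol gives an ether that withstands hydride, phosphonium and organomagnesium chemistry.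

Step 6
Reactants: 8 silyl ether ester
Product: 9 (3S)-3-[(tert-butyldimethylsilyl)oxy]-4-methylpentan-1-ol
Conditions: i-Bu2AlH (2.5 equiv), CH2Cl2, −78 to 0 °C; aq. KNaC4H4O6
Reagents that add atoms: none
Why: Hydride reduction of the ester to the primary alcohol by excess i-Bu2AlH, to which the secondary silyl ether is inert.

Step 7
Reactants: 9 primary alcohol
Product: 10 {[(3S)-1-bromo-4-methylpentan-3-yl]oxy}(tert-butyl)dimethylsilane
Conditions: CBr4, PPh3, CH2Cl2, 0 °C
Reagents that add atoms: carbon tetrabromide, BrC(Br)(Br)Br
Why: Appel reaction: bromide displaces the primary oxyphosphonium group by SN2, two bonds away from the stereocentre.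

Step 8
Reactants: 5 enone; 10 bromide
Product: 14 1-[(1R,2S,5R)-2-[(3S)-3-hydroxy-4-methylpentyl]-6,6-dimethylbicyclo[3.1.1]heptan-2-yl]butan-2-one, via Grignard reagent 11 (not isolated), via silyl enol ether 12 (not isolated), via silyl-protected ketone 13 (not isolated)
Conditions: 10, Mg, THF, 40 °C; then CuBr·SMe2 (10 mol %), HMPA, TMSCl, 5, THF, −78 to −30 °C; then HCl (1 M in MeOH), rt
Reagents that add atoms: none
Why: Copper-catalysed, chlorosilane-accelerated conjugate addition of a Grignard reagent to a β,β-disubstituted enone: the alkyl group enters C2 on the face anti to the gem-dimethyl bridge, which sets the quaternary centre with the new chain (the future ring B methylenes) syn to the methylene bridge and the oxobutyl arm syn to the gem-dimethyl bridge, and acidic methanol then cleaves the silyl enol ether and the TBS ether.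

Step 9
Reactants: 14 hydroxy ketone
Product: 15 (3S)-1-[(1R,2S,5R)-6,6-dimethyl-2-(2-oxobutyl)bicyclo[3.1.1]heptan-2-yl]-4-methylpentan-3-yl methanesulfonate
Conditions: MsCl, Et3N, CH2Cl2, 0 °C
Reagents that add atoms: methanesulfonyl chloride, CS(=O)(=O)Cl
Why: Sulfonylation of the secondary alcohol with retention at carbon turns the S carbinol into a leaving group; the ketone is unaffected at 0 °C.

Step 10
Reactants: 15 keto mesylate
Product: 16 1-(ring B unit)propan-1-one, i.e. 1-[6,6-dimethyl-3'-(propan-2-yl)spiro[bicyclo[3.1.1]heptane-2,1'-cyclopentan]-2'-yl]propan-1-one, propanoyl trans to isopropyl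
Conditions: KOt-Bu, t-BuOH/THF, 0 °C to rt
Reagents that add atoms: none
Why: Intramolecular enolate C-alkylation (5-exo-tet) under equilibrating conditions: the enolate on the methylene attached to pinane C2 displaces the mesylate with inversion, turning the S carbinol carbon into the R isopropyl-bearing carbon of ring B, whereas the enolate on the ethyl side could only form a seven-membered ring, and the new methine then settles trans to isopropyl.

Step 11
Reactants: 17 methyl 3-hydroxy-2,2-dimethylpropanoate
Product: 18 methyl 2,2-dimethyl-3-oxopropanoate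
Conditions: TEMPO (10 mol %), PhI(OAc)2, CH2Cl2, rt
Reagents that add atoms: none
Why: Oxoammonium-catalysed oxidation of a primary alcohol stops at the aldehyde under anhydrous conditions, and the quaternary α-carbon rules out enolisation.

Step 12
Reactants: 16 ring B ethyl ketone; 18 aldehyde ester
Product: 19 methyl 3-hydroxy-2,2,4-trimethyl-5-oxo-5-(ring B unit)pentanoate, mixture of isomers at C3 and C4
Conditions: LiN(i-Pr)2, THF, −78 °C; then 18, −78 °C; aq. NH4Cl
Reagents that add atoms: none
Why: Directed aldol addition: the amide base removes a proton kinetically from the ethyl CH2 and not from the hindered ring B methine, and the lithium enolate adds to the non-enolisable aldehyde faster than to its ester; the two new centres are uncontrolled and are erased in steps 13 and 14.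

Step 13
Reactants: 19 aldol adduct
Product: 20 methyl 2,2,4-trimethyl-3,5-dioxo-5-(ring B unit)pentanoate
Conditions: Dess–Martin periodinane, CH2Cl2, 0 °C to rt
Reagents that add atoms: none
Why: Dess–Martin oxidation converts the β-hydroxy ketone into the 1,3-diketone under non-basic conditions that avoid retro-aldol cleavage.

Step 14
Reactants: 20 diketo ester
Product: 21 4''-hydroxy-3'',5'',5'',6,6-pentamethyl-3'-(propan-2-yl)dispiro[bicyclo[3.1.1]heptane-2,1'-cyclopentane-2',1''-cyclohex[3]ene]-2'',6''-dione (ring A enol trione, saturated-ketone carbonyl trans to isopropyl)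
Conditions: LiN(i-Pr)2 (3 equiv), THF, −78 °C to rt; then 1 M HCl
Reagents that add atoms: none
Why: The first equivalent of base converts the 1,3-diketone into its lithium diketonate and a second removes the only other acidic hydrogen, on the ring B methine next to the inner ketone (the gem-dimethyl carbon is quaternary and the ester cannot enolise), giving a dianion whose terminal carbon, the future A/B spiro carbon, is its most basic and most nucleophilic site. The closest known reaction type is the acylation of 1,3-diketone dianions by esters at the terminal carbon, a Claisen condensation run here within one molecule in the manner of a Dieckmann cyclisation. Ring A closes by 6-exo-trig attack of this carbon on the ester carbonyl (enol-endo with respect to the nucleophile), and loss of methoxide leaves the ring A diketonate, which is too stabilised for the closure to reverse. The new quaternary stereocentre is controlled by the adjacent isopropyl-bearing stereocentre of ring B: the enolate is exocyclic to ring B, the chain can reach either face, and its bulky gem-dimethyl ester end should add opposite to the isopropyl group, so that the new ketone ends trans and the enone carbonyl cis to it. The step needs this face selectivity and C- rather than O-acylation; the first rests on the isopropyl group, the other face being flanked only by the hydrogen on the isopropyl-bearing carbon and the pinane bridgehead C1, and the second on the high charge density at the terminal carbon and on the reversibility of closure through the inner enolate oxygen, whose six-membered enol lactone is re-opened by the methoxide set free. Warming to room temperature lets the chelated diketonate rotate into the U-shaped conformer in which the ester carbon comes within reach of the terminal carbanion.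

Step 15
Reactants: 21 ring A enol trione
Product: 22 CNP0307059.1, 4''-methoxy-3'',5'',5'',6,6-pentamethyl-3'-(propan-2-yl)dispiro[bicyclo[3.1.1]heptane-2,1'-cyclopentane-2',1''-cyclohex[3]ene]-2'',6''-dione
Conditions: Me3SiCHN2, MeOH/toluene, 0 °C to rt
Reagents that add atoms: (trimethylsilyl)diazomethane, C[Si](C)(C)C=[N+]=[N-]
Why: O-Methylation of a vinylogous acid by a diazoalkane occurs only at oxygen, and the enol oxygen remote from the A/B spiro carbon, flanked by the gem-dimethyl group alone, is more accessible than the oxygen of the carbonyl beside the spiro carbon and its cis isopropyl neighbour; any regioisomeric ether can be hydrolysed back to 21 and recycled.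

Compound list
1 | (+)-β-pinene, (1R,5R)-6,6-dimethyl-2-methylidenebicyclo[3.1.1]heptane | C=C1CC[C@@H]2C[C@H]1C2(C)C | starting material
2 | (−)-nopinone, (1S,5R)-6,6-dimethylbicyclo[3.1.1]heptan-2-one | O=C1CC[C@@H]2C[C@H]1C2(C)C | intermediate
3 | diethyl {2-[methoxy(methyl)amino]-2-oxoethyl}phosphonate | CCOP(=O)(CC(=O)N(C)OC)OCC | starting material
4 | (2E)-2-[(1S,5R)-6,6-dimethylbicyclo[3.1.1]heptan-2-ylidene]-N-methoxy-N-methylacetamide | CON(C)C(=O)/C=C1\CC[C@@H]2C[C@H]1C2(C)C | intermediate
5 | (1E)-1-[(1S,5R)-6,6-dimethylbicyclo[3.1.1]heptan-2-ylidene]butan-2-one | CCC(=O)/C=C1\CC[C@@H]2C[C@H]1C2(C)C | intermediate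
6 | methyl 4-methyl-3-oxopentanoate | COC(=O)CC(=O)C(C)C | starting material
7 | methyl (3S)-3-hydroxy-4-methylpentanoate | COC(=O)C[C@H](O)C(C)C | intermediate
8 | methyl (3S)-3-[(tert-butyldimethylsilyl)oxy]-4-methylpentanoate | COC(=O)C[C@H](O[Si](C)(C)C(C)(C)C)C(C)C | intermediate
9 | (3S)-3-[(tert-butyldimethylsilyl)oxy]-4-methylpentan-1-ol | OCC[C@H](O[Si](C)(C)C(C)(C)C)C(C)C | intermediate
10 | {[(3S)-1-bromo-4-methylpentan-3-yl]oxy}(tert-butyl)dimethylsilane | BrCC[C@H](O[Si](C)(C)C(C)(C)C)C(C)C | intermediate
11 | {(3S)-3-[(tert-butyldimethylsilyl)oxy]-4-methylpentyl}magnesium bromide | Br[Mg]CC[C@H](O[Si](C)(C)C(C)(C)C)C(C)C | intermediate (not isolated)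
12 | trimethylsilyl enol ether of 13 (2-(trimethylsilyloxy)but-1-enyl group on pinane C2, stereocentres as in 13, enol ether geometry undefined) | CCC(O[Si](C)(C)C)=C[C@@]1(CC[C@H](O[Si](C)(C)C(C)(C)C)C(C)C)CC[C@@H]2C[C@H]1C2(C)C | intermediate (not isolated)
13 | 1-[(1R,2S,5R)-2-{(3S)-3-[(tert-butyldimethylsilyl)oxy]-4-methylpentyl}-6,6-dimethylbicyclo[3.1.1]heptan-2-yl]butan-2-one | CCC(=O)C[C@@]1(CC[C@H](O[Si](C)(C)C(C)(C)C)C(C)C)CC[C@@H]2C[C@H]1C2(C)C | intermediate (not isolated)
14 | 1-[(1R,2S,5R)-2-[(3S)-3-hydroxy-4-methylpentyl]-6,6-dimethylbicyclo[3.1.1]heptan-2-yl]butan-2-one | CCC(=O)C[C@@]1(CC[C@H](O)C(C)C)CC[C@@H]2C[C@H]1C2(C)C | intermediate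
15 | (3S)-1-[(1R,2S,5R)-6,6-dimethyl-2-(2-oxobutyl)bicyclo[3.1.1]heptan-2-yl]-4-methylpentan-3-yl methanesulfonate | CCC(=O)C[C@@]1(CC[C@H](OS(C)(=O)=O)C(C)C)CC[C@@H]2C[C@H]1C2(C)C | intermediate
16 | 1-(ring B unit)propan-1-one, propanoyl trans to isopropyl | CCC(=O)[C@@H]1[C@@H](C(C)C)CC[C@@]12CC[C@@H]3C[C@H]2C3(C)C | intermediate
17 | methyl 3-hydroxy-2,2-dimethylpropanoate | COC(=O)C(C)(C)CO | starting material
18 | methyl 2,2-dimethyl-3-oxopropanoate | COC(=O)C(C)(C)C=O | intermediate
19 | methyl 3-hydroxy-2,2,4-trimethyl-5-oxo-5-(ring B unit)pentanoate, isomer mixture at C3 and C4 | COC(=O)C(C)(C)C(O)C(C)C(=O)[C@@H]1[C@@H](C(C)C)CC[C@@]12CC[C@@H]3C[C@H]2C3(C)C | intermediate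
20 | methyl 2,2,4-trimethyl-3,5-dioxo-5-(ring B unit)pentanoate, isomer mixture at C4 | COC(=O)C(C)(C)C(=O)C(C)C(=O)[C@@H]1[C@@H](C(C)C)CC[C@@]12CC[C@@H]3C[C@H]2C3(C)C | intermediate
21 | ring A enol trione (O-desmethyl target), saturated-ketone carbonyl trans to isopropyl | OC1=C(C)C(=O)[C@@]2(C(=O)C1(C)C)[C@@H](C(C)C)CC[C@@]21CC[C@@H]2C[C@H]1C2(C)C | intermediate
22 | CNP0307059.1 | COC1=C(C)C(=O)[C@@]2(C(=O)C1(C)C)[C@@H](C(C)C)CC[C@@]21CC[C@@H]2C[C@H]1C2(C)C | target

Total step count: 15. Longest linear sequence: 11 steps (from 6 through steps 4–10 and 12–15 to 22).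

Steps most likely to fail

1. Step 14. What may go wrong: the hindered ring B methine hydrogen may not be removed from the lithium diketonate, so that no dianion forms and the monoanion lactonises through the inner enolate oxygen or is returned; or the acylation may proceed with poor facial selectivity. Fallback (the two rings are closed in the opposite order; it sets out from 15 and returns at 21): kinetic aldol addition of 15 to 18 (LiN(i-Pr)2, THF, −78 °C) should give the hydroxy keto ester mesylate F1, and Dess–Martin oxidation the open-chain diketo ester mesylate F2. With LiN(i-Pr)2 (2.2 equiv) the dianion then forms at the unhindered methylene attached to pinane C2, and Claisen closure should give the ring A trione mesylate F3, which is not isolated. On warming in THF/DMPU its enolate at the carbon between the two flanking ring A carbonyls, the future A/B spiro carbon, should close ring B by intramolecular C-alkylation (5-exo-tet, inversion at the mesylate carbon) to give 21. The flatter enone flank of ring A is expected to lie next to the isopropyl group.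

2. Step 10. What may go wrong: β-elimination of the mesylate by tert-butoxide or by the enolate may overtake substitution at the branched secondary carbon. Fallback (an epoxide replaces the sulfonate as electrophile; it sets out from 5 and returns at 16): copper-catalysed addition of (4-methylpent-3-en-1-yl)magnesium bromide to 5 under the conditions of step 8 should give the homoprenyl ketone F4. Shi epoxidation (KHSO5, K2CO3, MeCN/dimethoxymethane/buffer, with the fructose-derived ketone of the enantiomeric series that gives the S epoxide) should give the epoxy ketone F5. KOt-Bu in t-BuOH/THF then opens the epoxide at its secondary carbon by 5-exo attack of the enolate on the methylene attached to pinane C2, with inversion, giving the tertiary alcohol F6. Dehydration with Burgess reagent gives the isopropenyl ketone F7, and hydrogenation (H2, RhCl(PPh3)3, benzene, which leaves any tetrasubstituted alkene isomer untouched) gives 16.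

3. Step 8. What may go wrong: 1,4-addition at the hindered, fully substituted β-carbon may be slow, so that enolisation of 5 or 1,2-addition consumes the Grignard reagent. Fallback (a doubly activated acceptor; it sets out from 2 and returns at 13): Knoevenagel condensation of 2 with ethyl cyanoacetate (NH4OAc, AcOH, toluene, reflux with water removal) should give the alkylidene cyanoacetate F8. Reagent 11 (CuI cat., THF, −20 °C) adds to it on the face anti to the gem-dimethyl bridge to give the cyanoacetate adduct F9. Krapcho dealkoxycarbonylation (LiCl, wet DMSO, 140 °C) gives the nitrile F10. EtMgBr (toluene/Et2O, reflux) followed by hydrolysis of the magnesium imide with cold dilute acid gives 13, which is desilylated as in step 8.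

Further compounds
F1 | step 14 | methyl 3-hydroxy-6-[(1R,2S,5R)-2-{(3S)-3-(methanesulfonyloxy)-4-methylpentyl}-6,6-dimethylbicyclo[3.1.1]heptan-2-yl]-2,2,4-trimethyl-5-oxohexanoate | COC(=O)C(C)(C)C(O)C(C)C(=O)C[C@@]1(CC[C@H](OS(C)(=O)=O)C(C)C)CC[C@@H]2C[C@H]1C2(C)C
F2 | step 14 | methyl 6-[(1R,2S,5R)-2-{(3S)-3-(methanesulfonyloxy)-4-methylpentyl}-6,6-dimethylbicyclo[3.1.1]heptan-2-yl]-2,2,4-trimethyl-3,5-dioxohexanoate | COC(=O)C(C)(C)C(=O)C(C)C(=O)C[C@@]1(CC[C@H](OS(C)(=O)=O)C(C)C)CC[C@@H]2C[C@H]1C2(C)C
F3 | step 14 | (3S)-1-[6,6-dimethyl-2-(3,3,5-trimethyl-2,4,6-trioxocyclohexyl)bicyclo[3.1.1]heptan-2-yl]-4-methylpentan-3-yl methanesulfonate (pinane centres as in 15) | O=C1C(C)C(=O)C(C)(C)C(=O)C1[C@@]2(CC[C@H](OS(C)(=O)=O)C(C)C)CC[C@@H]3C[C@H]2C3(C)C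
F4 | step 10 | 1-[6,6-dimethyl-2-(4-methylpent-3-en-1-yl)bicyclo[3.1.1]heptan-2-yl]butan-2-one (pinane centres as in 14) | CCC(=O)C[C@@]1(CCC=C(C)C)CC[C@@H]2C[C@H]1C2(C)C
F5 | step 10 | 1-[2-{2-[(2S)-3,3-dimethyloxiran-2-yl]ethyl}-6,6-dimethylbicyclo[3.1.1]heptan-2-yl]butan-2-one (pinane centres as in 14) | CCC(=O)C[C@@]1(CC[C@@H]2OC2(C)C)CC[C@@H]3C[C@H]1C3(C)C
F6 | step 10 | analogue of 16 with 2-hydroxypropan-2-yl in place of isopropyl on ring B | CCC(=O)[C@@H]1[C@@H](C(C)(C)O)CC[C@@]12CC[C@@H]3C[C@H]2C3(C)C
F7 | step 10 | analogue of 16 with prop-1-en-2-yl in place of isopropyl on ring B | CCC(=O)[C@@H]1[C@@H](C(C)=C)CC[C@@]12CC[C@@H]3C[C@H]2C3(C)C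
F8 | step 8 | ethyl 2-cyano-2-[(1S,5R)-6,6-dimethylbicyclo[3.1.1]heptan-2-ylidene]acetate | CCOC(=O)C(C#N)=C1CC[C@@H]2C[C@H]1C2(C)C
F9 | step 8 | ethyl 2-cyano-2-[2-{(3S)-3-[(tert-butyldimethylsilyl)oxy]-4-methylpentyl}-6,6-dimethylbicyclo[3.1.1]heptan-2-yl]acetate (pinane centres as in 13, acetate α-carbon undefined) | CCOC(=O)C(C#N)[C@@]1(CC[C@H](O[Si](C)(C)C(C)(C)C)C(C)C)CC[C@@H]2C[C@H]1C2(C)C
F10 | step 8 | 2-[2-{(3S)-3-[(tert-butyldimethylsilyl)oxy]-4-methylpentyl}-6,6-dimethylbicyclo[3.1.1]heptan-2-yl]acetonitrile (pinane centres as in 13) | N#CC[C@@]1(CC[C@H](O[Si](C)(C)C(C)(C)C)C(C)C)CC[C@@H]2C[C@H]1C2(C)C
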